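A direct plan would prepare tridecyl(triphenyl)phosphonium bromide A1, join it after deprotonation with tetradecanal A2 in a Wittig reaction to give (Z)-heptacos-13-ene A3, and then convert A3 with carbon monoxide A4 and 2-phenylethanol A5 into the target by isomerising alkoxycarbonylation.
Its weakest steps would be the following.
Salt formation and olefination: making A1 and joining it with A2 would spend two operations and a stoichiometric phosphorus by-product on a double bond in A3 that is erased again.
Isomerising carbonylation: the double bond of A3 would have to migrate over twelve or thirteen positions to a chain end under pressurised A4 in an excess of A5, so slow conversion, branched esters and a waxy mixture that is hard to purify would be expected.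

**Strategy.** The route would rest on the C11–C12 bond in the middle of the unbranched octacosanoyl chain (C1 = ester carbonyl), a bond between two methylene carbons of like polarity and the only real task in a target whose sole ring, the phenyl ring, can be bought. A crossed Kolbe electrolysis would join the heptadecyl radical from octadecanoic acid with the 10-(2-phenylethoxycarbonyl)decyl radical from mono-2-phenylethyl dodecanedioate, each carboxyl group acting as a traceless handle lost as CO2. One anodic operation would thus complete the C28 chain with the ester already in place, from two commodity acids, with no phosphonium salt, olefination, alkene intermediate, carbon monoxide or chain-walking catalyst.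

Key step: step 2

Remark on the chemistry: the target has no stereocentre and no stereogenic double bond, so no step has to control configuration. Both primary alkyl radicals of the key step are assumed to couple without bias, so that the product distribution follows the molar ratio of the two acids.

**Step 1**
Reactants: 1 dodecanedioic acid; 2 2-phenylethanol
Product: 3 12-oxo-12-(2-phenylethoxy)dodecanoic acid (mono-2-phenylethyl dodecanedioate)
Conditions: 1 (3 equiv), 2 (1 equiv), TsOH·H2O (5 mol %), toluene, reflux, Dean–Stark; cool, filter off excess 1; SiO2 (hexane/EtOAc, 1 % AcOH)
Reagents that add atoms: none
Why: Fischer esterification with azeotropic removal of water; the two carboxyl groups of 1 are far apart and react independently, so a threefold excess of 1 should statistically place most of 2 in the monoester, the excess diacid being sparingly soluble in cold toluene and the diester far less polar than 3.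

**Step 2**
Reactants: 3 12-oxo-12-(2-phenylethoxy)dodecanoic acid; 4 octadecanoic acid (stearic acid)
Product: 5 2-phenylethyl octacosanoate (phenylethyl n-octacosanoate)
Conditions: 3 (1 equiv), 4 (4 equiv), NaOMe (5 mol % of total CO2H), MeOH with hexane as cosolvent for the waxy products, 50 °C, undivided cell, two smooth Pt foil electrodes, constant current 0.2 A cm−2, polarity reversed every few minutes, stopped at pH 7.5–8; AcOH, evaporate; SiO2 (hexane, then hexane/Et2O); recrystallise from acetone
Reagents that add atoms: none
Why: Crossed Kolbe electrolysis, in which the carboxylates of 3 and 4 are discharged at the Pt anode, the acyloxy radicals lose CO2 at once, and the 10-(2-phenylethoxycarbonyl)decyl and heptadecyl radicals, formed side by side at high concentration in the anode layer, combine to form the C11–C12 bond, while methanol is reduced to H2 at the cathode and the methoxide formed there is neutralised by the free acids. The closest known reaction type is the mixed Kolbe coupling of a fatty acid with a half ester of an alkanedioic acid, the classical way to lengthen unbranched fatty esters. No ring is closed and no stereocentre is formed. The step needs cross-coupling over homo-coupling: both radicals are unhindered primary alkyl radicals of like reactivity, so the fourfold excess of cheap 4 should steer most radicals from 3 into 5, and the homo-coupled by-products (the C34 alkane from 4, the C22 bis(2-phenylethyl) diester from 3) carry no and two ester groups and should separate from 5 on SiO2. It also needs radical coupling to outrun a second electron transfer to the carbocation, which unbranched primary radicals without a stabilising alpha substituent, smooth Pt, a high current density and a weakly acidic, only slightly neutralised methanol solution all favour. The ester and the unactivated phenyl ring of 3 should be spectators, since the adsorbed carboxylate layer is oxidised in preference to solvent and arene, and the electrolysis is ended before the medium turns basic enough for methanolysis of the 2-phenylethyl ester.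

**Compound list**
1 | dodecanedioic acid | OC(=O)CCCCCCCCCCC(=O)O | starting material
2 | 2-phenylethanol | OCCc1ccccc1 | starting material
3 | 12-oxo-12-(2-phenylethoxy)dodecanoic acid (mono-2-phenylethyl dodecanedioate) | OC(=O)CCCCCCCCCCC(=O)OCCc1ccccc1 | intermediate
4 | octadecanoic acid (stearic acid) | CCCCCCCCCCCCCCCCCC(=O)O | starting material
5 | 2-phenylethyl octacosanoate (phenylethyl n-octacosanoate) | CCCCCCCCCCCCCCCCCCCCCCCCCCCC(=O)OCCc1ccccc1 | target

**Total step count:** 2
**Longest linear sequence:** 2 (1 → 3 → 5; 4 enters in step 2)

**Steps most likely to fail** (the route has only two steps, so both are given, the riskier first)

Step 2. Waxy products may coat the anode, which would lower the effective current density and shift the course from radical coupling to two-electron oxidation. Statistical homo-coupling may consume 3, and the 2-phenylethyl ester may undergo methanolysis if the electrolyte is allowed to turn alkaline. The fallback replaces the anodic radical union by a polar alkyl–alkyl coupling; it sets out from 2 and comes back to the route at 5. Compound 2 would be esterified with 10-bromodecanoic acid F1 (TsOH·H2O, toluene, Dean–Stark) to 2-phenylethyl 10-bromodecanoate F2. 1-Bromooctadecane F3 would be converted with Mg turnings in THF into octadecylmagnesium bromide F4. Slow addition of F4 to F2 in THF at 20 °C in the presence of Li2CuCl4 (3 mol %) and N-methylpyrrolidone (4 equiv), conditions under which a primary bromide should couple much faster than an ester is attacked, should give 5 directly.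

Step 1. Over-esterification to the diester and losses in separating the soap-like monoester from diacid and diester may make the statistical monoesterification inefficient. The fallback differentiates the two carboxyl groups from the start instead of statistically; it sets out from 2 and comes back to the route at 3. Compound 2 would be acylated with commercially available 12-tert-butoxy-12-oxododecanoic acid F5 (DCC, DMAP cat., CH2Cl2, room temperature) to tert-butyl 2-phenylethyl dodecanedioate F6. The tert-butyl ester would then be cleaved with CF3CO2H in CH2Cl2, which should leave the primary 2-phenylethyl ester untouched, to give 3.

**Further compounds**
F1 | step 2 | 10-bromodecanoic acid | OC(=O)CCCCCCCCCBr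
F2 | step 2 | 2-phenylethyl 10-bromodecanoate | BrCCCCCCCCCC(=O)OCCc1ccccc1
F3 | step 2 | 1-bromooctadecane | CCCCCCCCCCCCCCCCCCBr
F4 | step 2 | octadecylmagnesium bromide | CCCCCCCCCCCCCCCCCC[Mg]Br
F5 | step 1 | 12-tert-butoxy-12-oxododecanoic acid | CC(C)(C)OC(=O)CCCCCCCCCCC(=O)O
F6 | step 1 | tert-butyl 2-phenylethyl dodecanedioate | CC(C)(C)OC(=O)CCCCCCCCCCC(=O)OCCc1ccccc1
A1 | direct plan | tridecyl(triphenyl)phosphonium bromide | CCCCCCCCCCCCC[P+](c1ccccc1)(c1ccccc1)c1ccccc1.[Br-]
A2 | direct plan | tetradecanal | CCCCCCCCCCCCCC=O
A3 | direct plan | (Z)-heptacos-13-ene | CCCCCCCCCCCC/C=C\CCCCCCCCCCCCC
A4 | direct plan | carbon monoxide | [C-]#[O+]
A5 | direct plan | 2-phenylethanol | OCCc1ccccc1
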